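The oxolane (O1, C2 aryl, C3 hydroxymethyl, C4 benzyl, C5) is disconnected at O1–C2. C2 is the only oxygenated benzylic carbon and carries the 3,4,5-trimethoxyphenyl ring; C7' on C4 is a plain CH2 whose ring has OH in place of OMe at one meta position. With that phenol as a mesylate, DDQ should take hydride only from the trimethoxybenzyl CH2 of an (S,S)-2,3-dibenzylbutane-1,4-diol, and the hydroxyl of the future C5 closes the ring and sets C2 in the same operation. The diol is reached from a Stobbe/asymmetric-hydrogenation butyrolactone by trans alkylation, benzyl-to-mesyl exchange and reduction.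

Key step: step 9

Assumption: (R,R)-Et-DuPHOS is taken as the ligand antipode that delivers the (S)-acid 6; if a test hydrogenation shows the opposite sense, the (S,S)-ligand is used and nothing else changes.

Remark: the (S,S) configuration of diol 14 carries over unchanged to C3 (S) and C4 (S) of the target, and the trans lactone translates into the 3,4-cis oxolane. The mesylate is installed only after the enolate chemistry because it would not survive alkoxide or amide bases, and the lactone is reduced with LiBH4, since NaBH4 alone is too weak.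

Step 1
Reactants: 1 3-hydroxy-4,5-dimethoxybenzaldehyde
Product: 2 3-(benzyloxy)-4,5-dimethoxybenzaldehyde
Conditions: BnBr, K2CO3, DMF, rt
Reagents that add atoms: benzyl bromide, BrCc1ccccc1
Why: Williamson ether synthesis on the only acidic OH; the benzyl ether will tolerate the alkoxide, hydride and amide bases of steps 2–5.

Step 2
Reactants: 2 3-(benzyloxy)-4,5-dimethoxybenzaldehyde; 3 dimethyl succinate
Product: 5 (E)-4-[3-(benzyloxy)-4,5-dimethoxyphenyl]-3-(methoxycarbonyl)but-3-enoic acid, via paraconic ester lactone 4 (not isolated)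
Conditions: NaOMe, MeOH, reflux; then 2 M HCl
Reagents that add atoms: none
Why: Stobbe condensation, in which the succinate enolate adds to the aldehyde, the alkoxide lactonises onto the distal ester to give 4, and E1cB opening of 4 gives the conjugated (E)-half ester as its carboxylate, which makes the sequence irreversible.

Step 3
Reactants: 5 (E)-4-[3-(benzyloxy)-4,5-dimethoxyphenyl]-3-(methoxycarbonyl)but-3-enoic acid
Product: 6 (3S)-4-[3-(benzyloxy)-4,5-dimethoxyphenyl]-3-(methoxycarbonyl)butanoic acid
Conditions: H2 (5 bar), [Rh(cod)((R,R)-Et-DuPHOS)]OTf (0.5 mol%), NaOMe (10 mol%), MeOH, rt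
Reagents that add atoms: none
Why: Rh-bisphosphine asymmetric hydrogenation of a Stobbe-type itaconate half ester, in which two-point binding of alkene and carboxylate to the chiral Rh centre selects the alkene face and sets the stereocentre that becomes C4 of the target; the homogeneous catalyst should leave the benzyl ether alone.

Step 4
Reactants: 6 (3S)-4-[3-(benzyloxy)-4,5-dimethoxyphenyl]-3-(methoxycarbonyl)butanoic acid
Product: 8 (4S)-4-[3-(benzyloxy)-4,5-dimethoxybenzyl]oxolan-2-one, via hydroxy acid 7 (not isolated)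
Conditions: KOH (1.0 equiv), EtOH, 0 °C; CaCl2, NaBH4, EtOH, −10 °C → rt; then 2 M HCl, rt
Reagents that add atoms: none
Why: Chemoselective ester reduction with calcium borohydride while the carboxylate salt stays untouched, followed by acid-promoted lactonisation of hydroxy acid 7; the stereocentre is not involved.

Step 5
Reactants: 8 (4S)-4-[3-(benzyloxy)-4,5-dimethoxybenzyl]oxolan-2-one; 9 3,4,5-trimethoxybenzyl chloride
Product: 11 (3S,4S)-4-[3-(benzyloxy)-4,5-dimethoxybenzyl]-3-(3,4,5-trimethoxybenzyl)oxolan-2-one, via lithium enolate 10 (not isolated)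
Conditions: LiHMDS, THF, −78 °C; then 9, DMPU, n-Bu4NI (cat.), −78 → −20 °C
Reagents that add atoms: none
Why: Lactone enolate alkylation (SN2) in which the electron-rich benzylic chloride approaches the enolate face anti to the C4 benzyl group, which should set the new C3 centre trans (3S).

Step 6
Reactants: 11 (3S,4S)-4-[3-(benzyloxy)-4,5-dimethoxybenzyl]-3-(3,4,5-trimethoxybenzyl)oxolan-2-one
Product: 12 (3S,4S)-4-(3-hydroxy-4,5-dimethoxybenzyl)-3-(3,4,5-trimethoxybenzyl)oxolan-2-one
Conditions: H2 (1 atm), 10% Pd/C, EtOAc–EtOH, rt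
Reagents that add atoms: none
Why: Hydrogenolysis of an aryl benzyl ether under neutral conditions, to which the lactone, the aryl methyl ethers and both stereocentres are inert.

Step 7
Reactants: 12 (3S,4S)-4-(3-hydroxy-4,5-dimethoxybenzyl)-3-(3,4,5-trimethoxybenzyl)oxolan-2-one
Product: 13 5-{[(3S,4S)-5-oxo-4-(3,4,5-trimethoxybenzyl)oxolan-3-yl]methyl}-2,3-dimethoxyphenyl methanesulfonate
Conditions: MsCl, Et3N, CH2Cl2, 0 °C
Reagents that add atoms: methanesulfonyl chloride, CS(=O)(=O)Cl
Why: Sulfonylation of the phenol, the only hydroxyl group present, without touching the lactone.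

Step 8
Reactants: 13 5-{[(3S,4S)-5-oxo-4-(3,4,5-trimethoxybenzyl)oxolan-3-yl]methyl}-2,3-dimethoxyphenyl methanesulfonate
Product: 14 (2S,3S)-2-{3-[(methylsulfonyl)oxy]-4,5-dimethoxybenzyl}-3-(3,4,5-trimethoxybenzyl)butane-1,4-diol
Conditions: LiBH4, THF, 0 °C → rt; then sat. aq. NH4Cl
Reagents that add atoms: none
Why: Lithium borohydride reduction of the lactone to the 1,4-diol, with the aryl sulfonate expected to be inert to borohydride and no stereocentre at risk, since the α-centre already has the stable trans configuration.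

Step 9
Reactants: 14 (2S,3S)-2-{3-[(methylsulfonyl)oxy]-4,5-dimethoxybenzyl}-3-(3,4,5-trimethoxybenzyl)butane-1,4-diol
Product: 16 [(2R,3S,4S)-4-{3-[(methylsulfonyl)oxy]-4,5-dimethoxybenzyl}-2-(3,4,5-trimethoxyphenyl)oxolan-3-yl]methanol, via benzylic cation 15 (not isolated)
Conditions: DDQ (1.0 equiv, in portions), CH2Cl2–AcOH (10:1), 4 Å MS, 0 °C → rt
Reagents that add atoms: none
Why: DDQ forms a charge-transfer complex with the more electron-rich 3,4,5-trimethoxyphenyl ring and abstracts hydride from its benzylic CH2 (the future C2), giving cation 15, which the para-methoxy group stabilises. The closest known reaction type is the DDQ oxidative cycloetherification of 4-alkoxybenzyl C–H bonds with a tethered alcohol, which is established for 2,3-dibenzylbutane-1,4-diols and gives 2-aryl oxolanes. The oxolane closes by 5-exo-trig attack of the hydroxyl of the future C5 on the cationic carbon, whereas the C9 hydroxyl could only close a four-membered ring and therefore stays free. The new C2 centre is controlled by the existing C3 and C4 centres: the aryl group should take the face opposite to the cis-disposed hydroxymethyl and benzyl groups, giving the (2R) 2,3-trans ring, and any cis isomer can re-ionise in the acidic medium and converge on the same product. Site selectivity between the two benzylic CH2 groups is needed and is secured by the meta mesylate, which makes the second ring the poorer donor; this disfavours hydride loss at C7' (and with it the regioisomeric oxolane or a second closure to a furofuran) as well as Friedel–Crafts capture of the cation by that ring. Further oxidation of the product's benzylic ether is held back by using one equivalent of DDQ added in portions.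

Step 10
Reactants: 16 [(2R,3S,4S)-4-{3-[(methylsulfonyl)oxy]-4,5-dimethoxybenzyl}-2-(3,4,5-trimethoxyphenyl)oxolan-3-yl]methanol
Product: 17 [(2R,3S,4S)-4-(3-hydroxy-4,5-dimethoxybenzyl)-2-(3,4,5-trimethoxyphenyl)oxolan-3-yl]methanol
Conditions: KOH, MeOH–H2O (4:1), 65 °C; then 1 M HCl to pH 5–6
Reagents that add atoms: none
Why: Hydroxide cleavage of the aryl methanesulfonate at the S–O bond frees the phenol, while the oxolane, the primary alcohol and the methyl ethers are stable to base and none of the three stereocentres is epimerisable under these conditions.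

Compound list
1 | 3-hydroxy-4,5-dimethoxybenzaldehyde | COc1cc(C=O)cc(O)c1OC | starting material
2 | 3-(benzyloxy)-4,5-dimethoxybenzaldehyde | COc1cc(C=O)cc(OCc2ccccc2)c1OC | intermediate
3 | dimethyl succinate | COC(=O)CCC(=O)OC | starting material
4 | methyl 2-[3-(benzyloxy)-4,5-dimethoxyphenyl]-5-oxooxolane-3-carboxylate (paraconic ester lactone; racemic diastereomer mixture) | COC(=O)C1CC(=O)OC1c1cc(OC)c(OC)c(OCc2ccccc2)c1 | intermediate (not isolated)
5 | (E)-4-[3-(benzyloxy)-4,5-dimethoxyphenyl]-3-(methoxycarbonyl)but-3-enoic acid | COC(=O)/C(CC(=O)O)=C/c1cc(OC)c(OC)c(OCc2ccccc2)c1 | intermediate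
6 | (3S)-4-[3-(benzyloxy)-4,5-dimethoxyphenyl]-3-(methoxycarbonyl)butanoic acid | OC(=O)C[C@H](Cc1cc(OC)c(OC)c(OCc2ccccc2)c1)C(=O)OC | intermediate
7 | (3S)-4-[3-(benzyloxy)-4,5-dimethoxyphenyl]-3-(hydroxymethyl)butanoic acid | OC(=O)C[C@H](Cc1cc(OC)c(OC)c(OCc2ccccc2)c1)CO | intermediate (not isolated)
8 | (4S)-4-[3-(benzyloxy)-4,5-dimethoxybenzyl]oxolan-2-one | O=C1C[C@H](Cc2cc(OC)c(OC)c(OCc3ccccc3)c2)CO1 | intermediate
9 | 3,4,5-trimethoxybenzyl chloride | COc1cc(CCl)cc(OC)c1OC | starting material
10 | lithium enolate of lactone 8 (lithium (3S)-3-[3-(benzyloxy)-4,5-dimethoxybenzyl]-2,3-dihydrofuran-5-olate) | [Li]OC1=C[C@H](Cc2cc(OC)c(OC)c(OCc3ccccc3)c2)CO1 | intermediate (not isolated)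
11 | (3S,4S)-4-[3-(benzyloxy)-4,5-dimethoxybenzyl]-3-(3,4,5-trimethoxybenzyl)oxolan-2-one (trans) | O=C1[C@@H](Cc2cc(OC)c(OC)c(OC)c2)[C@H](Cc2cc(OC)c(OC)c(OCc3ccccc3)c2)CO1 | intermediate
12 | (3S,4S)-4-(3-hydroxy-4,5-dimethoxybenzyl)-3-(3,4,5-trimethoxybenzyl)oxolan-2-one | O=C1[C@@H](Cc2cc(OC)c(OC)c(OC)c2)[C@H](Cc2cc(OC)c(OC)c(O)c2)CO1 | intermediate
13 | 5-{[(3S,4S)-5-oxo-4-(3,4,5-trimethoxybenzyl)oxolan-3-yl]methyl}-2,3-dimethoxyphenyl methanesulfonate | O=C1[C@@H](Cc2cc(OC)c(OC)c(OC)c2)[C@H](Cc2cc(OC)c(OC)c(OS(C)(=O)=O)c2)CO1 | intermediate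
14 | (2S,3S)-2-{3-[(methylsulfonyl)oxy]-4,5-dimethoxybenzyl}-3-(3,4,5-trimethoxybenzyl)butane-1,4-diol | COc1cc(C[C@H](CO)[C@@H](CO)Cc2cc(OC)c(OC)c(OC)c2)cc(OS(C)(=O)=O)c1OC | intermediate
15 | benzylic cation of 14 at the trimethoxybenzyl carbon | COc1cc(C[C@H](CO)[C@@H](CO)[CH+]c2cc(OC)c(OC)c(OC)c2)cc(OS(C)(=O)=O)c1OC | intermediate (not isolated)
16 | [(2R,3S,4S)-4-{3-[(methylsulfonyl)oxy]-4,5-dimethoxybenzyl}-2-(3,4,5-trimethoxyphenyl)oxolan-3-yl]methanol | COc1cc(C[C@@H]2CO[C@@H](c3cc(OC)c(OC)c(OC)c3)[C@@H]2CO)cc(OS(C)(=O)=O)c1OC | intermediate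
17 | [(2R,3S,4S)-4-(3-hydroxy-4,5-dimethoxybenzyl)-2-(3,4,5-trimethoxyphenyl)oxolan-3-yl]methanol | COc1cc(C[C@@H]2CO[C@@H](c3cc(OC)c(OC)c(OC)c3)[C@@H]2CO)cc(O)c1OC | target

Total step count: 10. Longest linear sequence: 10 steps (1 → 17); compounds 3 and 9 enter as purchased partners.

Steps most likely to fail

1. Step 9. Hydride abstraction may not discriminate cleanly between the two benzylic CH2 groups, and the benzylic ether C–H of the product may be oxidised further while diol is still present. The fallback introduces the benzylic oxygen by an aldol reaction and closes the ring with acid instead of by oxidation. It sets out from lactone 8. The lithium enolate of 8 (LiHMDS, THF, −78 °C) is added to commercial 3,4,5-trimethoxybenzaldehyde, which should give the trans aldol adduct (3R,4S)-4-[3-(benzyloxy)-4,5-dimethoxybenzyl]-3-[hydroxy(3,4,5-trimethoxyphenyl)methyl]oxolan-2-one F1; either carbinol epimer serves, because that centre is ionised later. LiAlH4 in THF reduces the lactone to the triol (2S,3S)-2-[3-(benzyloxy)-4,5-dimethoxybenzyl]-3-[hydroxy(3,4,5-trimethoxyphenyl)methyl]butane-1,4-diol F2. Catalytic camphorsulfonic acid in CH2Cl2 ionises the benzylic alcohol, and the hydroxyl of the future C5 closes the oxolane trans to the C3 substituent, which should give the benzyl ether [(2R,3S,4S)-4-[3-(benzyloxy)-4,5-dimethoxybenzyl]-2-(3,4,5-trimethoxyphenyl)oxolan-3-yl]methanol F3. Hydrogenolysis of the aryl benzyl ether (H2, Pd/C, EtOAc, stopped once F3 is consumed so that the benzylic C2–O1 bond is spared) comes back to the route at target 17.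

2. Step 5. Displacement of the benzylic chloride may be slow enough for proton transfer between enolate and product to compete, which would lead to double alkylation and erode trans control. The fallback replaces alkylation by acylation and deoxygenation. It sets out from lactone 8. The enolate (2 equiv LiHMDS, THF, −78 °C) is acylated with commercial 3,4,5-trimethoxybenzoyl chloride to give the keto lactone (3R,4S)-4-[3-(benzyloxy)-4,5-dimethoxybenzyl]-3-(3,4,5-trimethoxybenzoyl)oxolan-2-one F4, whose acidic C3 settles in the trans arrangement. Hydrogenation over Pd/C in AcOH with a trace of HClO4 reduces the aryl ketone to CH2 by way of the benzylic alcohol and cleaves the benzyl ether in the same operation. Any cis lactone would be equilibrated to trans with DBU. The fallback comes back to the route at phenol lactone 12.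

3. Step 3. Enantioface discrimination may be incomplete, or an E/Z mixture carried over from step 2 may lower it. The fallback replaces asymmetric catalysis by classical resolution. It sets out from alkene acid 5. Hydrogenation with an achiral homogeneous catalyst ([Rh(cod)(dppb)]BF4, H2, MeOH), which spares the benzyl ether, gives racemic 4-[3-(benzyloxy)-4,5-dimethoxyphenyl]-3-(methoxycarbonyl)butanoic acid F5. Salt formation with 1-phenylethylamine (whichever antipode forms the less soluble salt with the (S)-acid) and recrystallisation give the 1-phenylethylammonium salt of the (S)-acid F6. Dilute HCl liberates the acid, and the fallback comes back to the route at acid 6.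

Further compounds
F1 | step 9 | (3R,4S)-4-[3-(benzyloxy)-4,5-dimethoxybenzyl]-3-[hydroxy(3,4,5-trimethoxyphenyl)methyl]oxolan-2-one (carbinol epimers) | O=C1[C@@H](C(O)c2cc(OC)c(OC)c(OC)c2)[C@H](Cc2cc(OC)c(OC)c(OCc3ccccc3)c2)CO1
F2 | step 9 | (2S,3S)-2-[3-(benzyloxy)-4,5-dimethoxybenzyl]-3-[hydroxy(3,4,5-trimethoxyphenyl)methyl]butane-1,4-diol | COc1cc(C[C@H](CO)[C@@H](CO)C(O)c2cc(OC)c(OC)c(OC)c2)cc(OCc2ccccc2)c1OC
F3 | step 9 | [(2R,3S,4S)-4-[3-(benzyloxy)-4,5-dimethoxybenzyl]-2-(3,4,5-trimethoxyphenyl)oxolan-3-yl]methanol | COc1cc(C[C@@H]2CO[C@@H](c3cc(OC)c(OC)c(OC)c3)[C@@H]2CO)cc(OCc2ccccc2)c1OC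
F4 | step 5 | (3R,4S)-4-[3-(benzyloxy)-4,5-dimethoxybenzyl]-3-(3,4,5-trimethoxybenzoyl)oxolan-2-one | O=C1[C@@H](C(=O)c2cc(OC)c(OC)c(OC)c2)[C@H](Cc2cc(OC)c(OC)c(OCc3ccccc3)c2)CO1
F5 | step 3 | racemic 4-[3-(benzyloxy)-4,5-dimethoxyphenyl]-3-(methoxycarbonyl)butanoic acid | COC(=O)C(CC(=O)O)Cc1cc(OC)c(OC)c(OCc2ccccc2)c1
F6 | step 3 | 1-phenylethylammonium (3S)-4-[3-(benzyloxy)-4,5-dimethoxyphenyl]-3-(methoxycarbonyl)butanoate (configuration of the amine not encoded in the SMILES) | CC([NH3+])c1ccccc1.[O-]C(=O)C[C@H](Cc1cc(OC)c(OC)c(OCc2ccccc2)c1)C(=O)OC
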